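(The data are simulated with constants of no real substance; the scatter is artificial.)

At early times the two earlier runs climb alike: the fraction of the charged first end groups read as links rises at 0.0470 h⁻¹ in the summer run between 1.00 h and 3.00 h, and at 0.0467 h⁻¹ in the midnight run up to 90.0 min, although summer holds twice the solid. We therefore leave the solid charge out of the rate.

| flask | first end groups | third end groups | solid second end groups | remark | time |
|---|---|---|---|---|---|
| summer | 0.20 M | 0.10 M | 0.18 M | run made earlier |  |
| midnight | 0.20 M | 0.10 M | 0.090 M | run made earlier |  |
| elm | 0.20 M | 0.100 M | 0.180 M | everything together at the start | 8.0 h |
| birch | 0.20 M | 0.100 M (fed, over 6.0 h) | 0.180 M | all else is in the flask from the start; the feed brings no volume worth counting | 8.0 h |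
| cedar | 0.20 M (fed, over 6.0 h) | 0.100 M | 0.180 M | all else is in the flask from the start; the feed brings no volume worth counting | 8.0 h |

summer run (percent of the first end groups charged)

| time / h | links / % |
|---|---|
| 1.00 | 3.8 |
| 3.00 | 13.2 |
| 5.00 | 23.9 |
| 8.00 | 36.2 |

midnight run (percent of the first end groups charged)

| time / min | links / % |
|---|---|
| 8.00 | 0.7 |
| 20.0 | 1.4 |
| 40.0 | 1.4 |
| 90.0 | 7.0 |

(each reading ± 0.5 percentage points)

- the numbers in the tables scatter with a standard deviation of 0.5 percentage points
- at the start none of the solid second end groups is in solution

1. which flask leads in amount of links, in percent of the first end groups charged ("all alike" within 1.5 percentage points) (elm / birch / cedar / all alike)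
2. how much links is there at the end, in percent of the first end groups charged: elm
3. how much links is there at the end, in percent of the first end groups charged: birch
4. how much links is there at the end, in percent of the first end groups charged: cedar

Let x be the fraction of the charged first end groups standing as links, and let the gain per hour be k, a pseudo-first-order constant, times what remains. Across the summer run x rises at 0.0463 h⁻¹ while on average 80.0% remains, so we read k as 0.0579 h⁻¹. No integral is needed: the first pass gives x as k times the time, and we put that answer back, since on average one minus half of x remains. The rounds close on k times the time, divided by one plus half of that product.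

Elm repeats summer, so we say 36.2%. Both runs held third end groups at 0.10 M, so k tells nothing about their feed, and we keep k and set birch level with elm.

In cedar the first end groups enter evenly, so their mean time in the flask is 5.00 h. The first way gives 28.9% on the first pass, 24.8% on the second, and settles at 25.3%. The second way reads summer at that age, 23.9% at 5.00 h. They part by 1.4 percentage points. Run back from its first reading, the summer line reads zero at 0.330 h, and taking that from the mean time gives 23.8%. This comes from the same summer readings as the 23.9% itself, so it is no check; it shows that a late start of that size covers the gap. Just the first 5.51% of cedar's feed enters within that time, so we take the reading to be the one that cheats and commit to the first way.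

The forecast puts elm at 36%, birch at 26% and cedar at 25.6%, with elm leading, and so differs from us on birch, noting that “Third end groups are not visibly used up”.

The flasks give 36.9% for elm, 40.4% for birch and 32.0% for cedar, so birch leads.

    first end groups + second end groups ⇌ links (K = 150 M⁻¹, k = 0.240 M⁻¹ min⁻¹)
    second end groups + third end groups → links of the second sort (k = 0.250 M⁻¹ min⁻¹)
    solid second end groups ⇌ second end groups, rate k3*(cs3 - [second end groups]) while solid is left; crystals form when [second end groups] > cs3 (solubility = 0.120 M, k = 0.00240 min⁻¹)

Cedar stands 6.7 points above our reckoning, and read back through its mean time it has a constant of 0.0762 h⁻¹. The neighbouring flask is cedar read at 15 h, with a mean time of 12.0 h. The same reckoning gives 51.6%, and that flask holds 46.8% as links. Its constant read back is 0.0509 h⁻¹, while the solid second end groups go from 27.8% of their charge at 8.00 h to 0% at 15.0 h.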